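Everything rests on disconnecting C9–C10 in ring B. The feature exploited is C10, the fully substituted bridgehead carbon that holds the bridging ether oxygen, the C14 methyl group, C1 and C9: as part of ring A it can be turned into a tertiary cyclic oxocarbenium ion, and the enol silane of a C7 acetyl group (C8, C9) can add to it. One operation therefore makes the C9–C10 bond, closes seven-membered ring B of the 11-oxabicyclo[4.4.1]undecene core and sets C10 under control of C5. The precursor is the ring A oxepene methyl ketal bearing the C4 ester, with a trans γ-lactone at C5 whose C7 carries a 1-(trimethylsilyloxy)vinyl group.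

Key step: step 12

Remark (numbering): locants follow the germacrane-type skeleton: C1–C2 the CH2CH2 arm, C3=C4 the ring alkene (ester carbon C15 on C4), C5 the ether CH, C6 the lactone O–CH, C7 the lactone CH, C8 the acyloxy carbon, C9 the CH2, C10 the quaternary ether carbon (methyl C14), C11/C12/C13 the lactone α-carbon, carbonyl and exocyclic methylene; ring A = O, C10, C1–C5; ring B = O, C5–C10; "core" = 11-oxabicyclo[4.4.1]undec-3-ene with CO2Me on C4 and methyl on C10.

Step 1
Reactants: 1 (S)-5-(hydroxymethyl)furan-2(5H)-one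
Product: 2 (S)-5-{[(tert-butyldimethylsilyl)oxy]methyl}furan-2(5H)-one
Conditions: TBSCl, imidazole, CH2Cl2, 0 °C → rt
Reagents that add atoms: tert-butyldimethylsilyl chloride, CC(C)(C)[Si](C)(C)Cl
Why: Silyl ether formation (imidazole-promoted silylation of a primary alcohol) protects the hydroxyl through the organometallic step and adds the bulk that directs step 2.

Step 2
Reactants: 2 (S)-5-{[(tert-butyldimethylsilyl)oxy]methyl}furan-2(5H)-one; 3 prop-1-en-2-ylmagnesium bromide
Product: 5 (4R,5S)-5-{[(tert-butyldimethylsilyl)oxy]methyl}-4-(prop-1-en-2-yl)oxolan-2-one, via magnesium enolate 4 (not isolated)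
Conditions: 3 (2 equiv), CuBr·SMe2 (0.2 equiv), THF, −78 → −40 °C; then NH4Cl (aq)
Reagents that add atoms: none
Why: Copper-catalysed conjugate addition of a Grignard reagent to a butenolide: the γ-silyloxymethyl group blocks one face, so the isopropenyl group (a masked acetyl group) adds anti to it and sets C7 trans to C6.

Step 3
Reactants: 5 (4R,5S)-5-{[(tert-butyldimethylsilyl)oxy]methyl}-4-(prop-1-en-2-yl)oxolan-2-one
Product: 6 (4R,5S)-5-(hydroxymethyl)-4-(prop-1-en-2-yl)oxolan-2-one
Conditions: HF·pyridine, pyridine, THF, 0 °C → rt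
Reagents that add atoms: none
Why: Fluoride-mediated desilylation of a primary silyl ether under weakly acidic conditions that leave the γ-lactone closed.

Step 4
Reactants: 6 (4R,5S)-5-(hydroxymethyl)-4-(prop-1-en-2-yl)oxolan-2-one
Product: 7 (2S,3R)-5-oxo-3-(prop-1-en-2-yl)oxolane-2-carbaldehyde
Conditions: Dess–Martin periodinane, NaHCO3, CH2Cl2, 0 °C → rt; used crude
Reagents that add atoms: none
Why: Dess–Martin oxidation: the mild, buffered conditions stop at the aldehyde and should not epimerise the α-acyloxy centre C6.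

Step 5
Reactants: 7 (2S,3R)-5-oxo-3-(prop-1-en-2-yl)oxolane-2-carbaldehyde; 8 methyl acrylate
Product: 9 methyl 2-{(R)-hydroxy[(2S,3R)-5-oxo-3-(prop-1-en-2-yl)oxolan-2-yl]methyl}prop-2-enoate
Conditions: 8 (5 equiv), DABCO (1 equiv), 1,4-dioxane/H2O 1:1, rt
Reagents that add atoms: none
Why: Morita–Baylis–Hillman reaction: the DABCO–acrylate zwitterion should add to the α-acyloxy aldehyde anti to the polar C6–O bond and past H6, giving the 5,6-anti carbinol (5R), while the trans lactone is the thermodynamically preferred arrangement at C6.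

Step 6
Reactants: 9 methyl 2-{(R)-hydroxy[(2S,3R)-5-oxo-3-(prop-1-en-2-yl)oxolan-2-yl]methyl}prop-2-enoate
Product: 11 methyl 2-{(R)-[(2S,3S)-3-acetyl-5-oxooxolan-2-yl](hydroxy)methyl}prop-2-enoate, via secondary ozonide 10 (not isolated)
Conditions: O3, CH2Cl2, −78 °C (Sudan Red 7B as end-point indicator); then PPh3, −78 °C → rt
Reagents that add atoms: ozone, [O-][O+]=O
Why: Chemoselective ozonolysis: the electron-rich 1,1-disubstituted isopropenyl alkene reacts far faster with ozone than the electron-poor acrylate, and the C8 methyl ketone is unveiled only after the aldehyde stage, so no intramolecular aldol can interfere.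

Step 7
Reactants: 12 hex-5-en-2-one
Product: 13 5,5-dimethoxyhex-1-ene
Conditions: HC(OMe)3, MeOH, p-TsOH·H2O (cat.), rt; then Et3N
Reagents that add atoms: trimethyl orthoformate, COC(OC)OC
Why: Acid-catalysed ketalisation with orthoformate as dehydrating methanol source; hex-5-en-2-one supplies exactly C14, C10, C1, C2 and C3 (its terminal CH2 leaves in step 10), the chain length that a seven-membered ring A demands.

Step 8
Reactants: 13 5,5-dimethoxyhex-1-ene
Product: 14 2-methoxyhexa-1,5-diene
Conditions: TMSOTf, iPr2NEt, CH2Cl2, −20 °C → rt; distillation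
Reagents that add atoms: none
Why: Silyl triflate/amine-mediated elimination of methanol from a dimethyl ketal (ketal to enol ether); any internal enol ether regioisomer gives the same oxocarbenium ion in step 9 and hence the same product.

Step 9
Reactants: 11 methyl 2-{(R)-[(2S,3S)-3-acetyl-5-oxooxolan-2-yl](hydroxy)methyl}prop-2-enoate; 14 2-methoxyhexa-1,5-diene
Product: 15 methyl 2-{(R)-[(2S,3S)-3-acetyl-5-oxooxolan-2-yl][(2-methoxyhex-5-en-2-yl)oxy]methyl}prop-2-enoate (both ketal epimers)
Conditions: 14 (3 equiv), PPTS (5 mol%), CH2Cl2, 0 °C; then Et3N; Et3N-deactivated silica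
Reagents that add atoms: none
Why: Acid-catalysed addition of an alcohol to an enol ether (mixed-ketal formation, as in 2-methoxypropyl protection): the C5 hydroxyl captures the protonated enol ether under conditions too mild to touch the ketone or lactone, so no equilibrium ketalisation is needed and both C10 epimers are acceptable.

Step 10
Reactants: 15 methyl 2-{(R)-[(2S,3S)-3-acetyl-5-oxooxolan-2-yl][(2-methoxyhex-5-en-2-yl)oxy]methyl}prop-2-enoate
Product: 16 methyl (7R)-7-[(2S,3S)-3-acetyl-5-oxooxolan-2-yl]-2-methoxy-2-methyl-2,3,4,7-tetrahydrooxepine-6-carboxylate (both C10 epimers)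
Conditions: second-generation Grubbs catalyst (5 mol%), CH2Cl2 (5 mM), 40 °C
Reagents that add atoms: none
Why: Ring-closing metathesis: the ruthenium carbene formed at the terminal alkene closes onto the acrylate across the gem-disubstituted ketal tether to give ring A, whose C3=C4 bond can only be cis within a seven-membered ring, which is the required geometry (C2 cis to C5).

Step 11
Reactants: 16 methyl (7R)-7-[(2S,3S)-3-acetyl-5-oxooxolan-2-yl]-2-methoxy-2-methyl-2,3,4,7-tetrahydrooxepine-6-carboxylate
Product: 17 methyl (7R)-2-methoxy-2-methyl-7-{(2S,3S)-5-oxo-3-[1-(trimethylsilyloxy)ethenyl]oxolan-2-yl}-2,3,4,7-tetrahydrooxepine-6-carboxylate (both C10 epimers)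
Conditions: LiN(iPr)2 (1.1 equiv), TMSCl (3 equiv, present from the start), THF, −78 °C; pentane, filtration, no aqueous work-up; used at once
Reagents that add atoms: chlorotrimethylsilane, C[Si](C)(C)Cl
Why: Kinetic enolisation with in situ silyl trapping: the hindered amide removes a methyl proton (C9) faster than the C7 methine or the lactone and enoate protons at −78 °C, and immediate O-silylation forbids equilibration to the C7 enolate that would expel the lactone carboxylate.

Step 12
Reactants: 17 methyl (7R)-2-methoxy-2-methyl-7-{(2S,3S)-5-oxo-3-[1-(trimethylsilyloxy)ethenyl]oxolan-2-yl}-2,3,4,7-tetrahydrooxepine-6-carboxylate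
Product: 19 core keto lactone (C8 ketone; γ-lactone with C11 = CH2 trans-fused at C6–C7; 5R,6S,7S,10S), via ring A oxocarbenium triflate 18 (not isolated)
Conditions: TMSOTf (0.2 equiv), 4 Å MS, CH2Cl2 (5 mM), −78 → −40 °C; then NaHCO3 (aq)
Reagents that add atoms: none
Why: Proposed new method: TMSOTf removes the methoxy group from either C10 epimer of 17 to give the flat, tertiary ring A oxocarbenium ion 18, the C8 enol silane held on C7 adds to C10 through C9, and transfer of the silyl group to triflate releases the C8 ketone and regenerates the catalyst. The closest known reaction type is the silyl triflate-catalysed Mukaiyama-type addition of enol silanes to ketals, used intramolecularly on five- and six-membered cyclic oxocarbenium ions to build smaller oxa-bridged bicycles; attack on a seven-membered oxocarbenium ion to close a second seven-membered ring is not established. Ring B (O, C5, C6, C7, C8, C9, C10) closes in a 7-(enolendo)-endo-trig mode, both enol carbons and both atoms of the C10=O+ bond ending up in the new ring. The only new stereocentre, C10 (S), is controlled by C5 (R): a one-atom oxygen bridge can span C5 and C10 of the ten-membered carbocycle only in a cis sense, so C9 must bond to the face of the cation on which the C5–C6 bond lies, and both ketal epimers converge on the same ion. The step needs C-alkylation to win over proton loss to ring A enol ethers, O-alkylation and intermolecular reaction; the first two are reversible under the acidic silyl triflate conditions and funnel back to 18, the trans lactone holds the C7 enol silane and ring A at a dihedral angle that a seven-membered ring accommodates, and high dilution disfavours oligomers.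

Step 13
Reactants: 19 core keto lactone (5R,6S,7S,10S)
Product: 20 core 8β-hydroxy lactone (C8–OH on the face of C11; 5R,6S,7R,8R,10S)
Conditions: NaBH4, CeCl3·7H2O, MeOH/THF, −78 °C; then NH4Cl (aq)
Reagents that add atoms: none
Why: Luche reduction (1,2-selective and weakly basic, so the β-acyloxy ketone does not eliminate and the enoate is untouched): hydride should attack C8 from the exo face of ring B, opposite the ring A bridge and syn to H7, placing the hydroxyl on the face of C11 (8R).

Step 14
Reactants: 21 (R)-lactic acid; 22 2,2-dimethylpropanal (pivalaldehyde)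
Product: 23 (2R,5R)-2-tert-butyl-5-methyl-1,3-dioxolan-4-one
Conditions: p-TsOH·H2O (cat.), pentane, reflux, Dean–Stark trap; crystallisation of the cis isomer
Reagents that add atoms: none
Why: Acid-catalysed acetalisation with azeotropic removal of water (self-regeneration of stereocentres): the cis acetal, with tert-butyl and methyl on the same face, is the preferred and crystalline isomer and stores the lactate chirality at the acetal carbon.

Step 15
Reactants: 23 (2R,5R)-2-tert-butyl-5-methyl-1,3-dioxolan-4-one; 24 acetaldehyde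
Product: 26 (2R,5S)-2-tert-butyl-5-(1-hydroxyethyl)-5-methyl-1,3-dioxolan-4-one (carbinol epimers), via lithium enolate 25 (not isolated)
Conditions: LiN(iPr)2, THF, −78 °C; then 24, −78 °C; NH4Cl (aq)
Reagents that add atoms: none
Why: Aldol addition of a lithium enolate: acetaldehyde attacks the planar enolate on the face opposite the tert-butyl group, so the new C–C bond takes the place of the former hydrogen and the quaternary centre is set (5S) as the side chain requires, the carbinol centre being lost in step 16.

Step 16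
Reactants: 26 (2R,5S)-2-tert-butyl-5-(1-hydroxyethyl)-5-methyl-1,3-dioxolan-4-one
Product: 27 (2R,5S)-2-tert-butyl-5-ethenyl-5-methyl-1,3-dioxolan-4-one
Conditions: Burgess reagent, toluene, 70 °C
Reagents that add atoms: none
Why: Burgess dehydration (thermal syn-elimination of the sulfamate ester): the carbinol carbon has β-hydrogens only on its methyl group, so only the terminal vinyl group can form.

Step 17
Reactants: 27 (2R,5S)-2-tert-butyl-5-ethenyl-5-methyl-1,3-dioxolan-4-one
Product: 28 (S)-2-hydroxy-2-methylbut-3-enoic acid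
Conditions: LiOH, THF/H2O, 0 °C → rt; then HCl (aq) to pH 2
Reagents that add atoms: water (as aqueous LiOH), O
Why: Saponification of the dioxolanone (an acylal-type ester) releases the acetal as pivalaldehyde without touching the quaternary stereocentre.

Step 18
Reactants: 28 (S)-2-hydroxy-2-methylbut-3-enoic acid
Product: 30 (S)-2-methyl-2-[(triethylsilyl)oxy]but-3-enoic acid, via bis-silylated acid 29 (not isolated)
Conditions: TESOTf (2.5 equiv), 2,6-lutidine, CH2Cl2, −78 → 0 °C; then K2CO3, MeOH/H2O, 0 °C; citric acid (aq) to pH 4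
Reagents that add atoms: triethylsilyl trifluoromethanesulfonate, CC[Si](CC)(CC)OS(=O)(=O)C(F)(F)F
Why: Silylation of the tertiary alcohol with a silyl triflate followed by selective mild solvolysis of the far more labile silyl ester, which leaves the hindered tertiary silyl ether in place.

Step 19
Reactants: 20 core 8β-hydroxy lactone; 30 (S)-2-methyl-2-[(triethylsilyl)oxy]but-3-enoic acid
Product: 32 core 8β-[(S)-2-methyl-2-(triethylsilyloxy)but-3-enoyl]oxy lactone (C11 = CH2), via mixed anhydride 31 (not isolated)
Conditions: 30, 2,4,6-trichlorobenzoyl chloride, Et3N, THF, rt; then 20, DMAP, toluene, rt → 40 °C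
Reagents that add atoms: none
Why: Yamaguchi esterification: acyl transfer from the mixed anhydride through the DMAP acylpyridinium ion leaves the C8–O bond untouched (retention at C8), and the acid has no α-hydrogen, so its stereocentre cannot epimerise.

Step 20
Reactants: 32 core 8β-[(S)-2-methyl-2-(triethylsilyloxy)but-3-enoyl]oxy lactone
Product: 34 core 8β-ester with 11-[(dimethylamino)methyl] lactone (C11 epimers), via silyl ketene acetal 33 (not isolated)
Conditions: LiN(iPr)2 (1.1 equiv), TMSCl (present from the start), THF, −78 °C; then Me2N=CH2 I (Eschenmoser's salt), CH2Cl2, −78 °C → rt; NaHCO3 (aq)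
Reagents that add atoms: N,N-dimethylmethyleneiminium iodide, C[N+](C)=C.[I-]
Why: Mannich reaction of a silyl ketene acetal: the lactone CH2 (C11) is the only saturated ester α-position (the C8 ester has no α-hydrogen), immediate silyl trapping keeps the enolate from a Claisen-type attack on the neighbouring C8 ester, and the iminium ion then adds at C11, whose configuration is irrelevant.

Step 21
Reactants: 34 core 8β-ester with 11-[(dimethylamino)methyl] lactone
Product: 36 O-triethylsilyl ether of the target (α-methylene lactone; 5R,6S,7R,8R,10S,2'S), via trimethylammonium iodide 35 (not isolated)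
Conditions: MeI, CH2Cl2, rt; then NaHCO3 (aq), EtOAc, rt
Reagents that add atoms: none
Why: Exhaustive N-methylation followed by base-induced β-elimination of trimethylamine (Hofmann-type, E1cB) gives the conjugated α-methylene lactone under conditions too mild to affect the esters or the silyl ether.

Step 22
Reactants: 36 O-triethylsilyl ether of the target
Product: 37 CNP0325750.1 (target; 5R,6S,7R,8R,10S,2'S)
Conditions: HF·pyridine, pyridine, THF, 0 °C → rt
Reagents that add atoms: none
Why: Fluoride-mediated cleavage of the tertiary triethylsilyl ether under weakly acidic buffered conditions, chosen because basic fluoride sources could add to the α-methylene lactone or trigger acyl migration.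

Compound list
1 | (S)-5-(hydroxymethyl)furan-2(5H)-one | OC[C@H]1OC(=O)C=C1 | starting material
2 | (S)-5-{[(tert-butyldimethylsilyl)oxy]methyl}furan-2(5H)-one | CC(C)(C)[Si](C)(C)OC[C@H]1OC(=O)C=C1 | intermediate
3 | prop-1-en-2-ylmagnesium bromide | CC(=C)[Mg]Br | starting material
4 | bromomagnesium enolate of 5 (not isolated) | CC(C)(C)[Si](C)(C)OC[C@H]1OC(O[Mg]Br)=C[C@@H]1C(C)=C | intermediate
5 | (4R,5S)-5-{[(tert-butyldimethylsilyl)oxy]methyl}-4-(prop-1-en-2-yl)oxolan-2-one | CC(C)(C)[Si](C)(C)OC[C@H]1OC(=O)C[C@@H]1C(C)=C | intermediate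
6 | (4R,5S)-5-(hydroxymethyl)-4-(prop-1-en-2-yl)oxolan-2-one | OC[C@H]1OC(=O)C[C@@H]1C(C)=C | intermediate
7 | (2S,3R)-5-oxo-3-(prop-1-en-2-yl)oxolane-2-carbaldehyde | O=C[C@H]1OC(=O)C[C@@H]1C(C)=C | intermediate
8 | methyl acrylate | C=CC(=O)OC | starting material
9 | methyl 2-{(R)-hydroxy[(2S,3R)-5-oxo-3-(prop-1-en-2-yl)oxolan-2-yl]methyl}prop-2-enoate | C=C(C(=O)OC)[C@@H](O)[C@H]1OC(=O)C[C@@H]1C(C)=C | intermediate
10 | secondary ozonide of 9 (3-methyl-1,2,4-trioxolan-3-yl at C7; not isolated) | C=C(C(=O)OC)[C@@H](O)[C@H]1OC(=O)C[C@@H]1C2(C)OCOO2 | intermediate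
11 | methyl 2-{(R)-[(2S,3S)-3-acetyl-5-oxooxolan-2-yl](hydroxy)methyl}prop-2-enoate | C=C(C(=O)OC)[C@@H](O)[C@H]1OC(=O)C[C@@H]1C(C)=O | intermediate
12 | hex-5-en-2-one | CC(=O)CCC=C | starting material
13 | 5,5-dimethoxyhex-1-ene | COC(C)(OC)CCC=C | intermediate
14 | 2-methoxyhexa-1,5-diene | COC(=C)CCC=C | intermediate
15 | methyl 2-{(R)-[(2S,3S)-3-acetyl-5-oxooxolan-2-yl][(2-methoxyhex-5-en-2-yl)oxy]methyl}prop-2-enoate (both ketal epimers) | C=C(C(=O)OC)[C@@H](OC(C)(OC)CCC=C)[C@H]1OC(=O)C[C@@H]1C(C)=O | intermediate
16 | methyl (7R)-7-[(2S,3S)-3-acetyl-5-oxooxolan-2-yl]-2-methoxy-2-methyl-2,3,4,7-tetrahydrooxepine-6-carboxylate (both C10 epimers) | COC1(C)CCC=C(C(=O)OC)[C@@H](O1)[C@H]1OC(=O)C[C@@H]1C(C)=O | intermediate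
17 | methyl (7R)-2-methoxy-2-methyl-7-{(2S,3S)-5-oxo-3-[1-(trimethylsilyloxy)ethenyl]oxolan-2-yl}-2,3,4,7-tetrahydrooxepine-6-carboxylate (both C10 epimers; key-step precursor) | COC1(C)CCC=C(C(=O)OC)[C@@H](O1)[C@H]1OC(=O)C[C@@H]1C(=C)O[Si](C)(C)C | intermediate
18 | ring A 2-methyl oxocarbenium triflate derived from 17 (not isolated) | CC1=[O+][C@@H]([C@H]2OC(=O)C[C@@H]2C(=C)O[Si](C)(C)C)C(C(=O)OC)=CCC1.[O-]S(=O)(=O)C(F)(F)F | intermediate
19 | core keto lactone: C8 ketone, γ-lactone (C11 = CH2) trans-fused at C6–C7, 5R,6S,7S,10S (key-step product) | O=C1C[C@]2(C)CCC=C(C(=O)OC)[C@@H](O2)[C@H]2OC(=O)C[C@@H]21 | intermediate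
20 | core 8β-hydroxy lactone, 5R,6S,7R,8R,10S | O[C@@H]1C[C@]2(C)CCC=C(C(=O)OC)[C@@H](O2)[C@H]2OC(=O)C[C@@H]21 | intermediate
21 | (R)-lactic acid | C[C@@H](O)C(=O)O | starting material
22 | 2,2-dimethylpropanal (pivalaldehyde) | CC(C)(C)C=O | starting material
23 | (2R,5R)-2-tert-butyl-5-methyl-1,3-dioxolan-4-one | C[C@H]1O[C@@H](C(C)(C)C)OC1=O | intermediate
24 | acetaldehyde | CC=O | starting material
25 | lithium (2R)-2-tert-butyl-5-methyl-1,3-dioxol-4-olate (not isolated) | [Li+].CC1=C([O-])O[C@H](C(C)(C)C)O1 | intermediate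
26 | (2R,5S)-2-tert-butyl-5-(1-hydroxyethyl)-5-methyl-1,3-dioxolan-4-one (carbinol epimers) | CC(O)[C@]1(C)O[C@@H](C(C)(C)C)OC1=O | intermediate
27 | (2R,5S)-2-tert-butyl-5-ethenyl-5-methyl-1,3-dioxolan-4-one | C=C[C@]1(C)O[C@@H](C(C)(C)C)OC1=O | intermediate
28 | (S)-2-hydroxy-2-methylbut-3-enoic acid | C=C[C@](C)(O)C(=O)O | intermediate
29 | triethylsilyl (S)-2-methyl-2-[(triethylsilyl)oxy]but-3-enoate (not isolated) | C=C[C@](C)(O[Si](CC)(CC)CC)C(=O)O[Si](CC)(CC)CC | intermediate
30 | (S)-2-methyl-2-[(triethylsilyl)oxy]but-3-enoic acid | C=C[C@](C)(O[Si](CC)(CC)CC)C(=O)O | intermediate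
31 | mixed anhydride of 30 with 2,4,6-trichlorobenzoic acid (not isolated) | C=C[C@](C)(O[Si](CC)(CC)CC)C(=O)OC(=O)c1c(Cl)cc(Cl)cc1Cl | intermediate
32 | core 8β-[(S)-2-methyl-2-(triethylsilyloxy)but-3-enoyl]oxy lactone (C11 = CH2) | C=C[C@](C)(O[Si](CC)(CC)CC)C(=O)O[C@@H]1C[C@]2(C)CCC=C(C(=O)OC)[C@@H](O2)[C@H]2OC(=O)C[C@@H]21 | intermediate
33 | trimethylsilyl ketene acetal of the lactone of 32 (not isolated) | C=C[C@](C)(O[Si](CC)(CC)CC)C(=O)O[C@@H]1C[C@]2(C)CCC=C(C(=O)OC)[C@@H](O2)[C@H]2OC(O[Si](C)(C)C)=C[C@@H]21 | intermediate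
34 | 11-[(dimethylamino)methyl] lactone (C11 epimers) | C=C[C@](C)(O[Si](CC)(CC)CC)C(=O)O[C@@H]1C[C@]2(C)CCC=C(C(=O)OC)[C@@H](O2)[C@H]2OC(=O)C(CN(C)C)[C@@H]21 | intermediate
35 | 11-[(trimethylammonio)methyl] lactone iodide (not isolated) | C=C[C@](C)(O[Si](CC)(CC)CC)C(=O)O[C@@H]1C[C@]2(C)CCC=C(C(=O)OC)[C@@H](O2)[C@H]2OC(=O)C(C[N+](C)(C)C)[C@@H]21.[I-] | intermediate
36 | O-triethylsilyl ether of the target (α-methylene lactone) | C=C[C@](C)(O[Si](CC)(CC)CC)C(=O)O[C@@H]1C[C@]2(C)CCC=C(C(=O)OC)[C@@H](O2)[C@H]2OC(=O)C(=C)[C@@H]21 | intermediate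
37 | CNP0325750.1: core 8β-[(S)-2-hydroxy-2-methylbut-3-enoyl]oxy α-methylene γ-lactone, 5R,6S,7R,8R,10S,2'S | C=C[C@](C)(O)C(=O)O[C@@H]1C[C@]2(C)CCC=C(C(=O)OC)[C@@H](O2)[C@H]2OC(=O)C(=C)[C@@H]21 | target

Total step count: 22 (main line 15, enol ether branch 2, side-chain acid branch 5).
Longest linear sequence: 15 steps (1 → 37 through steps 1–6, 9–13 and 19–22).

Steps most likely to fail

Step 12 (proposed new method). The ionised ketal may lose a proton to ring A enol ethers faster than the transannular C–C bond forms, or the medium-ring closure may be outrun by intermolecular reaction. The fallback uses known chemistry, sets out from 11 and returns at 19: the C9–C10 bond is made intermolecularly and the rings are closed afterwards. Hydroxy ketone 11 is converted with excess LiN(iPr)2/TMSCl at −78 °C into the O5-silylated enol silane F1. Silyl triflate-catalysed Mukaiyama-type addition of F1 to the acyclic dimethyl ketal 13 gives, after mildly acidic work-up, the β-methoxy ketone F2. Camphorsulfonic acid in warm toluene (or DBU) eliminates methanol to the enone F3, whose C5 hydroxyl adds back in a reversible 7-endo oxa-Michael reaction to give the ring B oxepanone F4 as equilibrating C10 epimers. Ring-closing metathesis with second-generation Grubbs catalyst can close ring A only from the epimer with the butenyl chain cis to C4 and gives ketone 19; the other epimer is returned to the equilibration.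

Step 5. The slow amine-catalysed addition may allow epimerisation at C6 of the α-acyloxy aldehyde, and facial selectivity at C5 may be poor under the reversible conditions. The fallback sets out from 7 and returns at 9: hydroalumination of methyl propiolate with iBu2AlH/N-methylmorpholine N-oxide in THF at 0 °C gives the vinylaluminium reagent [1-(methoxycarbonyl)ethenyl]diisobutylaluminium F5, which adds to aldehyde 7 at −78 °C within minutes, under kinetic non-chelating control (attack anti to the C6–O bond), and gives 9 directly.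

Step 13. Hydride delivery may occur on the endo face of the flexible bicycle and give the C8 epimer. The fallback sets out from 19 and returns at 20: the reduction product formed in that case, the 8α-alcohol F6, is inverted by Mitsunobu reaction with 4-nitrobenzoic acid (PPh3, DIAD, toluene, 0 °C → rt) to the 8β 4-nitrobenzoate F7, and brief methanolysis (K2CO3, MeOH, 0 °C) gives 20.

Further compounds
F1 | step 12 | methyl 2-{(R)-[(2S,3S)-5-oxo-3-[1-(trimethylsilyloxy)ethenyl]oxolan-2-yl][(trimethylsilyl)oxy]methyl}prop-2-enoate | C=C(C(=O)OC)[C@@H](O[Si](C)(C)C)[C@H]1OC(=O)C[C@@H]1C(=C)O[Si](C)(C)C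
F2 | step 12 | methyl 2-{(R)-hydroxy[(2S,3S)-3-(3-methoxy-3-methylhept-6-enoyl)-5-oxooxolan-2-yl]methyl}prop-2-enoate (C10 epimers) | C=C(C(=O)OC)[C@@H](O)[C@H]1OC(=O)C[C@@H]1C(=O)CC(C)(OC)CCC=C
F3 | step 12 | methyl 2-{(R)-hydroxy[(2S,3S)-3-(3-methylhepta-2,6-dienoyl)-5-oxooxolan-2-yl]methyl}prop-2-enoate | C=C(C(=O)OC)[C@@H](O)[C@H]1OC(=O)C[C@@H]1C(=O)C=C(C)CCC=C
F4 | step 12 | ring B oxepanone: C5–O–C10 ether closed, C10 bearing methyl and but-3-enyl, C8 ketone, trans-fused lactone, acrylate on C5 (C10 epimers) | C=C(C(=O)OC)[C@H]1OC(C)(CCC=C)CC(=O)[C@H]2CC(=O)O[C@H]12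
F5 | step 5 | [1-(methoxycarbonyl)ethenyl]diisobutylaluminium | C=C(C(=O)OC)[Al](CC(C)C)CC(C)C
F6 | step 13 | core 8α-hydroxy lactone (C8 epimer of 20; 5R,6S,7R,8S,10S) | O[C@H]1C[C@]2(C)CCC=C(C(=O)OC)[C@@H](O2)[C@H]2OC(=O)C[C@@H]21
F7 | step 13 | core 8β-(4-nitrobenzoyl)oxy lactone | O=C(O[C@@H]1C[C@]2(C)CCC=C(C(=O)OC)[C@@H](O2)[C@H]2OC(=O)C[C@@H]21)c1ccc(cc1)[N+](=O)[O-]
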